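## Retrosynthetic overview

1. Target 46 ← oxidative lactonisation of an 8,12-diol ← endo Diels–Alder of acetoxy-cyclopentadiene 43 (guaiane half) with α-methylene lactone 42 (1,10-seco-eudesmane half), forming C1–C13′ and C3–C11′.
2. 43 ← syn-dehydration of tertiary allylic alcohol 21 ← Wharton transposition, Rubottom oxidation and cyclopentenone annulation on cycloheptanone 14 ← two conjugate additions to dienone 8 ← lipase desymmetrisation of meso-diacetate 2.
3. 42 ← organocerium methylation of enone 35 ← sulfide-mediated SN2′-type cuprate addition–elimination (sets C4′) on enone 29 ← Johnson–Claisen rearrangement of lipase-derived cyclohexenol 26.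
4. Ring order: cycloheptene (bought) → cyclopentene; cyclohexene (bought) → γ-lactone; then the norbornene (Diels–Alder); the guaianolide γ-lactone last.

Assumption and conventions: the lipase is assumed to hydrolyse the enantiotopic acetate that gives 3 and 24 as drawn, and ligand L* to give 10R in step 7 (otherwise lipase acetylation of the meso-diol, or ent-L*, is used); TBS = tert-butyldimethylsilyl, TMS = trimethylsilyl; guaiane locants with β = face of the C10 methyl.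

## Part A – guaiane half

Step 1
Reactants: 1 cyclohepta-1,3-diene
Product: 2 cis-cyclohept-2-ene-1,4-diyl diacetate (meso)
Conditions: Pd(OAc)2 (5 mol %), LiOAc, LiCl (cat.), p-benzoquinone, AcOH, 25 °C
Reagents that add atoms: acetic acid (CC(=O)O)
Why: Pd(II)-catalysed 1,4-diacetoxylation of a 1,3-diene; trans-acetoxypalladation then external acetate attack on the π-allyl gives the cis (meso) diacetate.

Step 2
Reactants: 2 cis-cyclohept-2-ene-1,4-diyl diacetate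
Product: 3 (1S,4R)-4-hydroxycyclohept-2-en-1-yl acetate
Conditions: lipase (Burkholderia cepacia lipase, a serine hydrolase), phosphate buffer pH 7, 25 °C
Reagents that add atoms: none
Why: Lipase-catalysed hydrolysis of one enantiotopic ester (enzymatic desymmetrisation of a meso-diacetate) sets both carbinol centres in one operation.

Step 3
Reactants: 3 (1S,4R)-4-hydroxycyclohept-2-en-1-yl acetate
Product: 4 (1S,4R)-4-(TBSO)cyclohept-2-en-1-yl acetate
Conditions: TBSCl, imidazole, DMF, rt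
Reagents that add atoms: tert-butyldimethylsilyl chloride (CC(C)(C)[Si](C)(C)Cl)
Why: Standard silylation of the free secondary alcohol; no stereocentre is touched.

Step 4
Reactants: 4 (1S,4R)-4-(TBSO)cyclohept-2-en-1-yl acetate
Product: 5 (1S,4R)-4-(TBSO)cyclohept-2-en-1-ol
Conditions: K2CO3 (cat.), MeOH, 0 °C
Reagents that add atoms: none
Why: Mild transesterification removes the acetate while the silyl ether survives.

Step 5
Reactants: 5 (1S,4R)-4-(TBSO)cyclohept-2-en-1-ol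
Product: 6 (4R)-4-(TBSO)cyclohept-2-en-1-one
Conditions: MnO2, CH2Cl2, rt
Reagents that add atoms: none
Why: Chemoselective oxidation of an allylic alcohol; the silyloxy stereocentre is untouched.

Step 6
Reactants: 6 (4R)-4-(TBSO)cyclohept-2-en-1-one
Product: 8 (4R)-4-(TBSO)cyclohepta-2,6-dien-1-one, via trimethylsilyl dienol ether 7 (not isolated)
Conditions: LDA, TMSCl, THF, −78 °C; then Pd(OAc)2, MeCN, rt
Reagents that add atoms: none
Why: Saegusa–Ito dehydrogenation; only the α′-CH2 can be enolised kinetically, so the new alkene is regiodefined.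

Step 7
Reactants: 8 (4R)-4-(TBSO)cyclohepta-2,6-dien-1-one; 9 1-bromobut-2-yne
Product: 11 (2S,3R,5R)-2-(but-2-yn-1-yl)-5-(TBSO)-3-methylcyclohept-6-en-1-one, via methylzinc enolate 10 (not isolated)
Conditions: Cu(OTf)2 (2 mol %), (R,S,S)-phosphoramidite L* (4 mol %), Me2Zn, PhMe, −30 °C; then 9, HMPA, THF, 0 °C; NH4Cl
Reagents that add atoms: dimethylzinc (C[Zn]C)
Why: Cu-catalysed asymmetric conjugate addition at the less hindered β-carbon (ligand control sets 10R), then alkylation of the regiodefined zinc enolate anti to the new methyl.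

Step 8
Reactants: 12 2-bromoprop-2-en-1-ol
Product: 13 [(2-bromoprop-2-en-1-yl)oxy](tert-butyl)dimethylsilane
Conditions: TBSCl, imidazole, DMF, rt
Reagents that add atoms: tert-butyldimethylsilyl chloride (CC(C)(C)[Si](C)(C)Cl)
Why: Standard silylation gives the precursor of the masked acrylate (C11–C13) unit.

Step 9
Reactants: 11 (2S,3R,5R)-2-(but-2-yn-1-yl)-5-(TBSO)-3-methylcyclohept-6-en-1-one; 13 [(2-bromoprop-2-en-1-yl)oxy](tert-butyl)dimethylsilane
Product: 14 (2S,3R,5R,6S)-2-(but-2-yn-1-yl)-5-(TBSO)-6-[3-(TBSO)prop-1-en-2-yl]-3-methylcycloheptan-1-one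
Conditions: 13, t-BuLi (2 equiv), Et2O, −78 °C; CuI (0.5 equiv); then 11, −78 → −40 °C; NH4Cl
Reagents that add atoms: none
Why: Gilman cuprate conjugate addition occurs anti to the γ-silyloxy group, giving the trans C7/C8 relationship of the guaianolide.

Step 10
Reactants: 14 (2S,3R,5R,6S)-2-(but-2-yn-1-yl)-5-(TBSO)-6-[3-(TBSO)prop-1-en-2-yl]-3-methylcycloheptan-1-one
Product: 15 (2S,3R,5R,6S)-5-(TBSO)-6-[3-(TBSO)prop-1-en-2-yl]-3-methyl-2-(2-oxobutyl)cycloheptan-1-one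
Conditions: (Ph3P)AuNTf2 (2 mol %), H2O, 1,4-dioxane, 60 °C
Reagents that add atoms: water (O)
Why: Gold-catalysed alkyne hydration; 5-exo-dig participation of the ring ketone puts the new carbonyl on the proximal alkyne carbon (1,4-diketone).

Step 11
Reactants: 15 (2S,3R,5R,6S)-5-(TBSO)-6-[3-(TBSO)prop-1-en-2-yl]-3-methyl-2-(2-oxobutyl)cycloheptan-1-one
Product: 16 8α,12-bis(TBSO)-1βH,7αH,10αH-guaia-4,11(13)-dien-3-one
Conditions: t-BuOK (cat.), t-BuOH/THF, rt
Reagents that add atoms: none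
Why: Intramolecular aldol condensation (cyclopentenone annulation); only attack of the ethyl-ketone CH2 on the ring ketone can dehydrate to a conjugated enone, and H-1 stays cis to the C10 methyl.

Step 12
Reactants: 16 8α,12-bis(TBSO)-1βH,7αH,10αH-guaia-4,11(13)-dien-3-one
Product: 18 2β-hydroxy-8α,12-bis(TBSO)-1βH-guaia-4,11(13)-dien-3-one, via trimethylsilyl dienol ether 17 (not isolated)
Conditions: LDA, TMSCl, THF, −78 °C; then DMDO, acetone/CH2Cl2, −78 °C; then aq. citric acid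
Reagents that add atoms: dimethyldioxirane (CC1(C)OO1)
Why: Rubottom oxidation of the kinetic α′-silyl enol ether; the oxidant approaches anti to the C1–C10 bond, giving the 2β-alcohol (cis to H-1).

Step 13
Reactants: 18 2β-hydroxy-8α,12-bis(TBSO)-1βH-guaia-4,11(13)-dien-3-one
Product: 19 4β,5β-epoxy-2β-hydroxy-8α,12-bis(TBSO)-1βH-guai-11(13)-en-3-one
Conditions: t-BuOOH, DBU, CH2Cl2, 0 °C → rt
Reagents that add atoms: tert-butyl hydroperoxide (CC(C)(C)OO)
Why: Nucleophilic (Weitz–Scheffer) epoxidation of the enone from the β-face, syn to H-1 and the 2-OH and anti to C10; the isolated alkene is inert.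

Step 14
Reactants: 19 4β,5β-epoxy-2β-hydroxy-8α,12-bis(TBSO)-1βH-guai-11(13)-en-3-one
Product: 20 8α,12-bis(TBSO)-1βH-guaia-3,11(13)-diene-2β,5β-diol
Conditions: N2H4·H2O, AcOH (cat.), MeOH, 0 °C → rt
Reagents that add atoms: none
Why: Wharton transposition; the hydrazone opens the epoxide and loses N2, giving the C3=C4 alkene and retaining the 5β C–O bond.

Step 15
Reactants: 20 8α,12-bis(TBSO)-1βH-guaia-3,11(13)-diene-2β,5β-diol
Product: 21 2α-acetoxy-8α,12-bis(TBSO)-1βH-guaia-3,11(13)-dien-5β-ol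
Conditions: PPh3, DIAD, AcOH, THF, 0 °C → rt
Reagents that add atoms: acetic acid (CC(=O)O)
Why: Mitsunobu esterification inverts the secondary allylic C2 carbinol (SN2) to the required 2α-acetate; the tertiary 5-OH does not react.

## Part B – seco-eudesmane half

Step 16
Reactants: 22 cyclohexa-1,3-diene
Product: 23 cis-cyclohex-2-ene-1,4-diyl diacetate (meso)
Conditions: Pd(OAc)2 (5 mol %), LiOAc, LiCl (cat.), p-benzoquinone, AcOH, 25 °C
Reagents that add atoms: acetic acid (CC(=O)O)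
Why: Pd(II)-catalysed 1,4-diacetoxylation; catalytic chloride enforces external acetate attack and hence the cis (meso) product.

Step 17
Reactants: 23 cis-cyclohex-2-ene-1,4-diyl diacetate
Product: 24 (1R,4S)-4-hydroxycyclohex-2-en-1-yl acetate
Conditions: lipase (Burkholderia cepacia lipase, a serine hydrolase), phosphate buffer pH 7, 25 °C
Reagents that add atoms: none
Why: Lipase-catalysed desymmetrisation of the meso-diacetate sets the first stereocentres of this half.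

Step 18
Reactants: 24 (1R,4S)-4-hydroxycyclohex-2-en-1-yl acetate
Product: 25 (1R,4S)-4-(TBSO)cyclohex-2-en-1-yl acetate
Conditions: TBSCl, imidazole, DMF, rt
Reagents that add atoms: tert-butyldimethylsilyl chloride (CC(C)(C)[Si](C)(C)Cl)
Why: Standard silylation; the silylated carbon becomes the lactone C–O carbon (C8′).

Step 19
Reactants: 25 (1R,4S)-4-(TBSO)cyclohex-2-en-1-yl acetate
Product: 26 (1R,4S)-4-(TBSO)cyclohex-2-en-1-ol
Conditions: K2CO3 (cat.), MeOH, 0 °C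
Reagents that add atoms: none
Why: Transesterification frees the allylic alcohol needed for the sigmatropic step.

Step 20
Reactants: 26 (1R,4S)-4-(TBSO)cyclohex-2-en-1-ol
Product: 28 ethyl 2-[(1R,6S)-6-(TBSO)cyclohex-2-en-1-yl]acetate, via ketene acetal 27 (not isolated)
Conditions: MeC(OEt)3, EtCO2H (cat.), xylene, 140 °C (−EtOH)
Reagents that add atoms: triethyl orthoacetate (CCOC(C)(OCC)OCC)
Why: Johnson–Claisen rearrangement; the suprafacial [3,3] shift delivers CH2CO2Et syn to the departing oxygen, hence cis to OTBS, and moves the alkene to C5′=C6′.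

Step 21
Reactants: 28 ethyl 2-[(1R,6S)-6-(TBSO)cyclohex-2-en-1-yl]acetate
Product: 29 ethyl 2-[(1R,6S)-6-(TBSO)-4-oxocyclohex-2-en-1-yl]acetate
Conditions: Rh2(cap)4 (1 mol %), t-BuOOH, K2CO3, CH2Cl2, rt
Reagents that add atoms: tert-butyl hydroperoxide (CC(C)(C)OO)
Why: Radical allylic oxidation to the enone at the only allylic CH2; the tertiary allylic C–H is hindered and deactivated by the neighbouring oxygen.

Step 22
Reactants: 29 ethyl 2-[(1R,6S)-6-(TBSO)-4-oxocyclohex-2-en-1-yl]acetate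
Product: 31 ethyl 2-[(1S,2R,6S)-6-(TBSO)-3-(1-hydroxyethyl)-4-oxo-2-(phenylsulfanyl)cyclohexyl]acetate (epimers at C3/C1′), via dimethylaluminium enolate 30 (not isolated)
Conditions: Me3Al, PhSH, CH2Cl2, 0 °C; then 29, THF, −78 °C; then MeCHO, −78 °C; 1 M HCl
Reagents that add atoms: benzenethiol (Sc1ccccc1); acetaldehyde (CC=O)
Why: Thia-Michael addition anti to the C1 side chain gives a regiodefined aluminium enolate that undergoes aldol addition to acetaldehyde (three-component coupling).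

Step 23
Reactants: 31 ethyl 2-[(1S,2R,6S)-6-(TBSO)-3-(1-hydroxyethyl)-4-oxo-2-(phenylsulfanyl)cyclohexyl]acetate
Product: 33 ethyl 2-[(1S,2R,3Z,6S)-6-(TBSO)-3-ethylidene-4-oxo-2-(phenylsulfanyl)cyclohexyl]acetate, via mesylate 32 (not isolated)
Conditions: MsCl, Et3N, CH2Cl2, 0 °C → rt
Reagents that add atoms: none
Why: Mesylation and E1cB elimination give the thermodynamic ethylidene enone (methyl anti to C=O) and erase the two uncontrolled centres; the sulfide stays as an allylic leaving group.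

Step 24
Reactants: 33 ethyl 2-[(1S,2R,3Z,6S)-6-(TBSO)-3-ethylidene-4-oxo-2-(phenylsulfanyl)cyclohexyl]acetate; 34 tert-butyl(3-iodopropoxy)dimethylsilane
Product: 35 ethyl 2-[(1R,6S)-6-(TBSO)-4-oxo-3-[(2R)-5-(TBSO)pentan-2-yl]cyclohex-2-en-1-yl]acetate
Conditions: 34, t-BuLi (2 equiv), Et2O, −78 °C; CuI (0.5 equiv); then 33, −78 → −20 °C; NH4Cl
Reagents that add atoms: none
Why: SN2′-type cuprate addition–elimination; the cuprate attacks the ethylidene carbon anti to the pseudoaxial C–S bond (held by A(1,3) strain) and thiolate loss regenerates the ring enone, setting the (2R) side-chain centre.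

Step 25
Reactants: 35 ethyl 2-[(1R,6S)-6-(TBSO)-4-oxo-3-[(2R)-5-(TBSO)pentan-2-yl]cyclohex-2-en-1-yl]acetate
Product: 36 ethyl 2-[(1R,4R,6S)-6-(TBSO)-4-hydroxy-4-methyl-3-[(2R)-5-(TBSO)pentan-2-yl]cyclohex-2-en-1-yl]acetate
Conditions: MeLi, CeCl3, THF, −78 °C; NH4Cl
Reagents that add atoms: methyllithium ([Li]C)
Why: Non-basic organocerium 1,2-addition to the enone (ester untouched at −78 °C) occurs anti to the pseudoaxial OTBS, placing the new OH cis to it.

Step 26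
Reactants: 36 ethyl 2-[(1R,4R,6S)-6-(TBSO)-4-hydroxy-4-methyl-3-[(2R)-5-(TBSO)pentan-2-yl]cyclohex-2-en-1-yl]acetate
Product: 37 (3aR,6R,7aS)-6-hydroxy-5-[(2R)-5-hydroxypentan-2-yl]-6-methyl-3a,6,7,7a-tetrahydro-1-benzofuran-2(3H)-one
Conditions: TBAF, THF, 0 °C → rt
Reagents that add atoms: none
Why: Fluoride desilylation; the liberated cis-γ-alkoxide closes onto the ethyl ester to give the cis-fused γ-lactone.

Step 27
Reactants: 37 (3aR,6R,7aS)-6-hydroxy-5-[(2R)-5-hydroxypentan-2-yl]-6-methyl-3a,6,7,7a-tetrahydro-1-benzofuran-2(3H)-one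
Product: 40 (3aS,6R,7aS)-6-hydroxy-5-[(2R)-5-hydroxypentan-2-yl]-6-methyl-3-methylidene-3a,6,7,7a-tetrahydro-1-benzofuran-2(3H)-one, via Mannich base 38 (not isolated), via methiodide 39 (not isolated)
Conditions: LDA (3.3 equiv), THF, −78 °C; CH2=NMe2+ I−, −78 → 0 °C; then MeI, MeOH; then NaHCO3, EtOAc/H2O
Reagents that add atoms: N,N-dimethylmethyleneiminium iodide (C=[N+](C)C.[I-])
Why: Eschenmoser α-methylenation (Mannich reaction of the lactone enolate, N-quaternisation, β-elimination); the two hydroxyls are carried as alkoxides.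

Step 28
Reactants: 40 (3aS,6R,7aS)-6-hydroxy-5-[(2R)-5-hydroxypentan-2-yl]-6-methyl-3-methylidene-3a,6,7,7a-tetrahydro-1-benzofuran-2(3H)-one
Product: 41 (4R)-4-[(3aS,6R,7aS)-6-hydroxy-6-methyl-3-methylidene-2-oxo-2,3,3a,6,7,7a-hexahydro-1-benzofuran-5-yl]pentyl acetate
Conditions: Ac2O, pyridine, CH2Cl2, 0 °C
Reagents that add atoms: acetic anhydride (CC(=O)OC(C)=O)
Why: Acylation selects the primary alcohol over the hindered tertiary allylic alcohol.

Step 29
Reactants: 41 (4R)-4-[(3aS,6R,7aS)-6-hydroxy-6-methyl-3-methylidene-2-oxo-2,3,3a,6,7,7a-hexahydro-1-benzofuran-5-yl]pentyl acetate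
Product: 42 (4R)-4-[(3aS,6R,7aS)-6-methyl-3-methylidene-2-oxo-6-(trimethylsilyloxy)-2,3,3a,6,7,7a-hexahydro-1-benzofuran-5-yl]pentyl acetate
Conditions: 1-(trimethylsilyl)imidazole, CH2Cl2, rt
Reagents that add atoms: 1-(trimethylsilyl)imidazole (C[Si](C)(C)n1ccnc1)
Why: Temporary silylation shields the tertiary allylic alcohol from the dehydrating agent of the next step.

## Part C – union and completion

Step 30
Reactants: 21 2α-acetoxy-8α,12-bis(TBSO)-1βH-guaia-3,11(13)-dien-5β-ol; 42 (4R)-4-[(3aS,6R,7aS)-6-methyl-3-methylidene-2-oxo-6-(trimethylsilyloxy)-2,3,3a,6,7,7a-hexahydro-1-benzofuran-5-yl]pentyl acetate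
Product: 44 endo Diels–Alder adduct (spiro-norbornene dimer; 2-OAc on the one-carbon bridge syn to the spiro-lactone bridge; 8α-OTBS; 12-OTBS; 10′-OTMS), via acetoxy diene 43 (not isolated)
Conditions: Burgess reagent, 42 (3 equiv), PhMe (0.5 M), 25 → 45 °C
Reagents that add atoms: none
Why: Burgess syn-dehydration toward H-1 gives the cyclopentadiene, trapped at once in an endo Diels–Alder reaction on the α-face (syn to the acyloxy group, anti to the C10 methyl), with the dienophile CH2 bonding to the fully substituted C1.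

Step 31
Reactants: 44 endo Diels–Alder adduct
Product: 45 8,12,10′-triol of the adduct
Conditions: HF·pyridine, pyridine, THF, 0 °C → rt
Reagents that add atoms: none
Why: Buffered fluoride removes the two TBS ethers and the TMS ether without touching the acetates or lactone.

Step 32
Reactants: 45 8,12,10′-triol of the adduct
Product: 46 target compound CNP0257312.1
Conditions: TEMPO (cat.), PhI(OAc)2, CH2Cl2, rt
Reagents that add atoms: none
Why: TEMPO oxidation of the primary allylic alcohol to the enal, lactol formation with the 8-OH and further oxidation give the trans-fused α-methylene-γ-lactone; the tertiary alcohol is inert.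

## Compound list

1 | cyclohepta-1,3-diene | C1=CC=CCCC1 | starting material
2 | cis-cyclohept-2-ene-1,4-diyl diacetate (meso) | CC(=O)O[C@@H]1C=C[C@H](OC(C)=O)CCC1 | intermediate
3 | (1S,4R)-4-hydroxycyclohept-2-en-1-yl acetate | CC(=O)O[C@@H]1C=C[C@H](O)CCC1 | intermediate
4 | (1S,4R)-4-(TBSO)cyclohept-2-en-1-yl acetate | CC(=O)O[C@@H]1C=C[C@H](O[Si](C)(C)C(C)(C)C)CCC1 | intermediate
5 | (1S,4R)-4-(TBSO)cyclohept-2-en-1-ol | O[C@@H]1C=C[C@H](O[Si](C)(C)C(C)(C)C)CCC1 | intermediate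
6 | (4R)-4-(TBSO)cyclohept-2-en-1-one | O=C1C=C[C@H](O[Si](C)(C)C(C)(C)C)CCC1 | intermediate
7 | (7R)-7-(TBSO)-3-(trimethylsilyloxy)cyclohepta-1,3-diene | C[Si](C)(C)OC1=CCC[C@@H](O[Si](C)(C)C(C)(C)C)C=C1 | intermediate
8 | (4R)-4-(TBSO)cyclohepta-2,6-dien-1-one | O=C1C=C[C@H](O[Si](C)(C)C(C)(C)C)CC=C1 | intermediate
9 | 1-bromobut-2-yne | CC#CCBr | starting material
10 | methylzinc enolate of (3R,5R)-5-(TBSO)-3-methylcyclohept-6-en-1-one | C[Zn]OC1=C[C@H](C)C[C@@H](O[Si](C)(C)C(C)(C)C)C=C1 | intermediate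
11 | (2S,3R,5R)-2-(but-2-yn-1-yl)-5-(TBSO)-3-methylcyclohept-6-en-1-one | O=C1C=C[C@H](O[Si](C)(C)C(C)(C)C)C[C@@H](C)[C@@H]1CC#CC | intermediate
12 | 2-bromoprop-2-en-1-ol | OCC(Br)=C | starting material
13 | [(2-bromoprop-2-en-1-yl)oxy](tert-butyl)dimethylsilane | C=C(Br)CO[Si](C)(C)C(C)(C)C | intermediate
14 | (2S,3R,5R,6S)-2-(but-2-yn-1-yl)-5-(TBSO)-6-[3-(TBSO)prop-1-en-2-yl]-3-methylcycloheptan-1-one | O=C1C[C@@H](C(=C)CO[Si](C)(C)C(C)(C)C)[C@H](O[Si](C)(C)C(C)(C)C)C[C@@H](C)[C@@H]1CC#CC | intermediate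
15 | (2S,3R,5R,6S)-5-(TBSO)-6-[3-(TBSO)prop-1-en-2-yl]-3-methyl-2-(2-oxobutyl)cycloheptan-1-one | O=C1C[C@@H](C(=C)CO[Si](C)(C)C(C)(C)C)[C@H](O[Si](C)(C)C(C)(C)C)C[C@@H](C)[C@@H]1CC(=O)CC | intermediate
16 | 8α,12-bis(TBSO)-1βH,7αH,10αH-guaia-4,11(13)-dien-3-one | CC1=C2C[C@@H](C(=C)CO[Si](C)(C)C(C)(C)C)[C@H](O[Si](C)(C)C(C)(C)C)C[C@@H](C)[C@@H]2CC1=O | intermediate
17 | 8α,12-bis(TBSO)-3-(trimethylsilyloxy)-1βH-guaia-2,4,11(13)-triene | CC1=C2C[C@@H](C(=C)CO[Si](C)(C)C(C)(C)C)[C@H](O[Si](C)(C)C(C)(C)C)C[C@@H](C)[C@@H]2C=C1O[Si](C)(C)C | intermediate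
18 | 2β-hydroxy-8α,12-bis(TBSO)-1βH-guaia-4,11(13)-dien-3-one | CC1=C2C[C@@H](C(=C)CO[Si](C)(C)C(C)(C)C)[C@H](O[Si](C)(C)C(C)(C)C)C[C@@H](C)[C@@H]2[C@@H](O)C1=O | intermediate
19 | 4β,5β-epoxy-2β-hydroxy-8α,12-bis(TBSO)-1βH-guai-11(13)-en-3-one | C[C@]12O[C@]13C[C@@H](C(=C)CO[Si](C)(C)C(C)(C)C)[C@H](O[Si](C)(C)C(C)(C)C)C[C@@H](C)[C@@H]3[C@@H](O)C2=O | intermediate
20 | 8α,12-bis(TBSO)-1βH-guaia-3,11(13)-diene-2β,5β-diol | CC1=C[C@H](O)[C@H]2[C@H](C)C[C@@H](O[Si](C)(C)C(C)(C)C)[C@H](C(=C)CO[Si](C)(C)C(C)(C)C)C[C@@]12O | intermediate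
21 | 2α-acetoxy-8α,12-bis(TBSO)-1βH-guaia-3,11(13)-dien-5β-ol | CC1=C[C@@H](OC(C)=O)[C@H]2[C@H](C)C[C@@H](O[Si](C)(C)C(C)(C)C)[C@H](C(=C)CO[Si](C)(C)C(C)(C)C)C[C@@]12O | intermediate
22 | cyclohexa-1,3-diene | C1=CC=CCC1 | starting material
23 | cis-cyclohex-2-ene-1,4-diyl diacetate (meso) | CC(=O)O[C@H]1C=C[C@@H](OC(C)=O)CC1 | intermediate
24 | (1R,4S)-4-hydroxycyclohex-2-en-1-yl acetate | CC(=O)O[C@H]1C=C[C@@H](O)CC1 | intermediate
25 | (1R,4S)-4-(TBSO)cyclohex-2-en-1-yl acetate | CC(=O)O[C@H]1C=C[C@@H](O[Si](C)(C)C(C)(C)C)CC1 | intermediate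
26 | (1R,4S)-4-(TBSO)cyclohex-2-en-1-ol | O[C@H]1C=C[C@@H](O[Si](C)(C)C(C)(C)C)CC1 | intermediate
27 | 1-ethoxyvinyl ether of 26 (ketene acetal) | C=C(OCC)O[C@H]1C=C[C@@H](O[Si](C)(C)C(C)(C)C)CC1 | intermediate
28 | ethyl 2-[(1R,6S)-6-(TBSO)cyclohex-2-en-1-yl]acetate | CCOC(=O)C[C@@H]1C=CCC[C@@H]1O[Si](C)(C)C(C)(C)C | intermediate
29 | ethyl 2-[(1R,6S)-6-(TBSO)-4-oxocyclohex-2-en-1-yl]acetate | CCOC(=O)C[C@@H]1C=CC(=O)C[C@@H]1O[Si](C)(C)C(C)(C)C | intermediate
30 | dimethylaluminium enolate of the 2-(phenylsulfanyl) ketone | CCOC(=O)C[C@@H]1[C@@H](Sc2ccccc2)C=C(O[Al](C)C)C[C@@H]1O[Si](C)(C)C(C)(C)C | intermediate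
31 | ethyl 2-[(1S,2R,6S)-6-(TBSO)-3-(1-hydroxyethyl)-4-oxo-2-(phenylsulfanyl)cyclohexyl]acetate (epimers at C3/C1′) | CCOC(=O)C[C@@H]1[C@@H](Sc2ccccc2)C(C(C)O)C(=O)C[C@@H]1O[Si](C)(C)C(C)(C)C | intermediate
32 | methanesulfonate of 31 | CCOC(=O)C[C@@H]1[C@@H](Sc2ccccc2)C(C(C)OS(C)(=O)=O)C(=O)C[C@@H]1O[Si](C)(C)C(C)(C)C | intermediate
33 | ethyl 2-[(1S,2R,3Z,6S)-6-(TBSO)-3-ethylidene-4-oxo-2-(phenylsulfanyl)cyclohexyl]acetate | CCOC(=O)C[C@@H]1[C@@H](Sc2ccccc2)/C(=C\C)C(=O)C[C@@H]1O[Si](C)(C)C(C)(C)C | intermediate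
34 | tert-butyl(3-iodopropoxy)dimethylsilane | CC(C)(C)[Si](C)(C)OCCCI | starting material
35 | ethyl 2-[(1R,6S)-6-(TBSO)-4-oxo-3-[(2R)-5-(TBSO)pentan-2-yl]cyclohex-2-en-1-yl]acetate | CCOC(=O)C[C@@H]1C=C([C@H](C)CCCO[Si](C)(C)C(C)(C)C)C(=O)C[C@@H]1O[Si](C)(C)C(C)(C)C | intermediate
36 | ethyl 2-[(1R,4R,6S)-6-(TBSO)-4-hydroxy-4-methyl-3-[(2R)-5-(TBSO)pentan-2-yl]cyclohex-2-en-1-yl]acetate | CCOC(=O)C[C@@H]1C=C([C@H](C)CCCO[Si](C)(C)C(C)(C)C)[C@](C)(O)C[C@@H]1O[Si](C)(C)C(C)(C)C | intermediate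
37 | (3aR,6R,7aS)-6-hydroxy-5-[(2R)-5-hydroxypentan-2-yl]-6-methyl-3a,6,7,7a-tetrahydro-1-benzofuran-2(3H)-one | O=C1C[C@@H]2C=C([C@H](C)CCCO)[C@](C)(O)C[C@@H]2O1 | intermediate
38 | 3-[(dimethylamino)methyl] derivative of 37 (Mannich base) | CN(C)CC1C(=O)O[C@H]2C[C@@](C)(O)C([C@H](C)CCCO)=C[C@H]21 | intermediate
39 | trimethylammonium iodide of 38 | C[N+](C)(C)CC1C(=O)O[C@H]2C[C@@](C)(O)C([C@H](C)CCCO)=C[C@H]21.[I-] | intermediate
40 | (3aS,6R,7aS)-6-hydroxy-5-[(2R)-5-hydroxypentan-2-yl]-6-methyl-3-methylidene-3a,6,7,7a-tetrahydro-1-benzofuran-2(3H)-one | C=C1C(=O)O[C@H]2C[C@@](C)(O)C([C@H](C)CCCO)=C[C@H]21 | intermediate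
41 | (4R)-4-[(3aS,6R,7aS)-6-hydroxy-6-methyl-3-methylidene-2-oxo-2,3,3a,6,7,7a-hexahydro-1-benzofuran-5-yl]pentyl acetate | C=C1C(=O)O[C@H]2C[C@@](C)(O)C([C@H](C)CCCOC(C)=O)=C[C@H]21 | intermediate
42 | (4R)-4-[(3aS,6R,7aS)-6-methyl-3-methylidene-2-oxo-6-(trimethylsilyloxy)-2,3,3a,6,7,7a-hexahydro-1-benzofuran-5-yl]pentyl acetate | C=C1C(=O)O[C@H]2C[C@@](C)(O[Si](C)(C)C)C([C@H](C)CCCOC(C)=O)=C[C@H]21 | intermediate
43 | 2α-acetoxy-8α,12-bis(TBSO)-7αH,10αH-guaia-1(5),3,11(13)-triene | CC(=O)O[C@@H]1C=C(C)C2=C1[C@H](C)C[C@@H](O[Si](C)(C)C(C)(C)C)[C@@H](C2)C(=C)CO[Si](C)(C)C(C)(C)C | intermediate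
44 | endo Diels–Alder adduct of 43 and 42 (2-OAc, 8-OTBS, 12-OTBS, 10′-OTMS) | CC(C)(C)[Si](C)(C)O[C@@H]2C[C@@H](C)[C@]34C[C@]5(C(=O)O[C@H]6C[C@@](C)(O[Si](C)(C)C)C([C@H](C)CCCOC(C)=O)=C[C@H]65)[C@H](C(C)=C3C[C@H]2C(=C)CO[Si](C)(C)C(C)(C)C)[C@H]4OC(C)=O | intermediate
45 | 8,12,10′-triol of the adduct | O[C@@H]2C[C@@H](C)[C@]34C[C@]5(C(=O)O[C@H]6C[C@@](C)(O)C([C@H](C)CCCOC(C)=O)=C[C@H]65)[C@H](C(C)=C3C[C@H]2C(=C)CO)[C@H]4OC(C)=O | intermediate
46 | CNP0257312.1 | C=C1C(=O)O[C@@H]2C[C@@H](C)[C@]34C[C@]5(C(=O)O[C@H]6C[C@@](C)(O)C([C@H](C)CCCOC(C)=O)=C[C@H]65)[C@H](C(C)=C3C[C@@H]12)[C@H]4OC(C)=O | target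

## Step count and risks

Total step count: 32. Longest linear sequence: 17 steps (1–7, 9–15, 30–32; the other half, 16–29 then 30–32, is equally long).

The three steps most likely to fail:

**Step 30 (dehydration and Diels–Alder).** The dehydration could go toward C6 instead of C1, the acetoxy diene can undergo [1,5]-H shifts, and the regio-, facial and endo selectivity of the cycloaddition rest on analogy with the natural dimers. Fallback: from diol 20, MnO2 oxidises the allylic C2 carbinol to 5β-hydroxy-guaia-3,11(13)-dien-2-one F1. Burgess dehydration of this β-hydroxy ketone, which can only go toward the acidic C1–H, in the presence of 42 releases the cyclopentadienone F2. It has no sp3 C–H to shift and is trapped as the bridged ketone F3. NaBH4 reduces the bridge carbonyl from the less hindered alkene face to the bridge alcohol F4, and Ac2O/DMAP acetylation re-joins the route at 44. Facial control then rests on the C10 methyl alone.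

**Step 24 (cuprate addition–elimination).** The C4′ configuration depends on attack anti to the C–S bond of one alkene geometry. Fallback: from enone 29, the thia-Michael/aldol step is run with 4-(TBSO)butanal to give the β-hydroxy sulfide F5, which is dehydrated (MsCl, Et3N) to the silyloxybutylidene enone F6. Me2CuLi then forms the C4′–CH3 bond instead of the C4′–C3′ bond, which gives the opposite configuration at C4′ for the same facial bias, and re-joins the route at 35.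

**Step 7 (first conjugate addition on the dienone).** Site selectivity between the two enone halves, base-induced loss of silanol from 8 (to tropone) and the alkylation of the zinc enolate are all uncertain. Fallback: from enone 6, LDA/PhSSPh gives the α′-phenylthio enone F7. The alkenyl cuprate of step 9 adds trans to OTBS to give ketone F8. mCPBA gives the sulfoxide F9, and thermolysis (PhMe, 80 °C) places the new double bond only on the sulfur side, giving enone F10. Cu-catalysed Me2Zn addition with the same ligand, followed by alkylation of the zinc enolate with 9, re-joins the route at 14.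

Further compounds

F1 | step 30 | 5β-hydroxy-8α,12-bis(TBSO)-1βH-guaia-3,11(13)-dien-2-one | CC1=CC(=O)[C@H]2[C@H](C)C[C@@H](O[Si](C)(C)C(C)(C)C)[C@H](C(=C)CO[Si](C)(C)C(C)(C)C)C[C@@]12O
F2 | step 30 | 8α,12-bis(TBSO)-guaia-1(5),3,11(13)-trien-2-one | O=C1C=C(C)C2=C1[C@H](C)C[C@@H](O[Si](C)(C)C(C)(C)C)[C@@H](C2)C(=C)CO[Si](C)(C)C(C)(C)C
F3 | step 30 | bridge-ketone (2-oxo) analogue of 44 | CC(C)(C)[Si](C)(C)O[C@@H]2C[C@@H](C)[C@]34C[C@]5(C(=O)O[C@H]6C[C@@](C)(O[Si](C)(C)C)C([C@H](C)CCCOC(C)=O)=C[C@H]65)[C@H](C(C)=C3C[C@H]2C(=C)CO[Si](C)(C)C(C)(C)C)C4=O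
F4 | step 30 | bridge-alcohol (2-hydroxy) analogue of 44 | CC(C)(C)[Si](C)(C)O[C@@H]2C[C@@H](C)[C@]34C[C@]5(C(=O)O[C@H]6C[C@@](C)(O[Si](C)(C)C)C([C@H](C)CCCOC(C)=O)=C[C@H]65)[C@H](C(C)=C3C[C@H]2C(=C)CO[Si](C)(C)C(C)(C)C)[C@H]4O
F5 | step 24 | ethyl 2-[(1S,2R,6S)-6-(TBSO)-3-[1-hydroxy-4-(TBSO)butyl]-4-oxo-2-(phenylsulfanyl)cyclohexyl]acetate | CCOC(=O)C[C@@H]1[C@@H](Sc2ccccc2)C(C(O)CCCO[Si](C)(C)C(C)(C)C)C(=O)C[C@@H]1O[Si](C)(C)C(C)(C)C
F6 | step 24 | ethyl 2-[(1S,2R,3Z,6S)-6-(TBSO)-3-[4-(TBSO)butylidene]-4-oxo-2-(phenylsulfanyl)cyclohexyl]acetate | CCOC(=O)C[C@@H]1[C@@H](Sc2ccccc2)/C(=C\CCCO[Si](C)(C)C(C)(C)C)C(=O)C[C@@H]1O[Si](C)(C)C(C)(C)C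
F7 | step 7 | (4R)-4-(TBSO)-7-(phenylsulfanyl)cyclohept-2-en-1-one | O=C1C=C[C@H](O[Si](C)(C)C(C)(C)C)CCC1Sc1ccccc1
F8 | step 7 | (3S,4R)-4-(TBSO)-3-[3-(TBSO)prop-1-en-2-yl]-7-(phenylsulfanyl)cycloheptan-1-one | O=C1C[C@@H](C(=C)CO[Si](C)(C)C(C)(C)C)[C@H](O[Si](C)(C)C(C)(C)C)CCC1Sc1ccccc1
F9 | step 7 | (3S,4R)-4-(TBSO)-3-[3-(TBSO)prop-1-en-2-yl]-7-(phenylsulfinyl)cycloheptan-1-one | O=C1C[C@@H](C(=C)CO[Si](C)(C)C(C)(C)C)[C@H](O[Si](C)(C)C(C)(C)C)CCC1S(=O)c1ccccc1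
F10 | step 7 | (5R,6S)-5-(TBSO)-6-[3-(TBSO)prop-1-en-2-yl]cyclohept-2-en-1-one | O=C1C[C@@H](C(=C)CO[Si](C)(C)C(C)(C)C)[C@H](O[Si](C)(C)C(C)(C)C)CC=C1
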